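The synthesis rests on closing dihydropyran ring B last, by forming the O9–C10 enol-ether bond (labels below). C10 is the exocyclic carbon of fulvene ring A and the δ-carbon of the C5 carbonyl, hence a latent vinylogous acyl carbon, and O9 reaches it through C8–C7–C6–C11. A rhodium-catalysed allenic Pauson–Khand reaction of a sulfonylallene–ynedione builds rings A and C and leaves a phenylsulfonyl nucleofuge on C10. After imine, enamine-aldol and Mannich closures of rings E, D and F, fluoride frees O9, which displaces sulfinate by 6-endo addition–elimination. The precursor is a δ-phenylsulfonyl dienone with a silyloxyethyl chain and no pyran; enol acetylation then unveils the acetoxyfulvene.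

Key step: step 21

Atom labels used throughout:
- ring A (fulvene) = C5(OAc)–C6–C11–C12–C13
- ring B (dihydropyran) = C6–C7–C8–O9–C10–C11
- ring C (seven-membered carbocycle) = C10–C11–C12–C22–C19–C20–C21
- ring D (cyclohexene) = C12–C13–C14–C15–C16–C22
- ring E (pyrrolidine) = C16–N17–C18–C19–C22
- ring F (azepanone) = C14–C15–C16–N17–C24–C25–C27(=O)
- C23 = methyl on C22, C26 = methyl on C25; hydroxyls sit on C14 and C16
- R = 7-[(tert-butyldiphenylsilyl)oxy]-5-[(4-methoxybenzyl)oxy]hept-3-yn-1-yl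

Assumptions:
- 1, 2 and 18 are taken as commercially available.
- The carbon that becomes C6 is made racemic in step 1 and is carried as a mixture (carbinol, allene axis, ring carbon) until it becomes sp2 in step 22.
- 27 is drawn as the C14 epimer that is carried on.
- 29 is written as its C5-keto tautomer.

Step 1
Reactants: 1 tert-butyldimethyl(pent-4-yn-1-yloxy)silane; 2 3-[(tert-butyldiphenylsilyl)oxy]propanal
Product: 3 8-[(tert-butyldimethylsilyl)oxy]-1-[(tert-butyldiphenylsilyl)oxy]oct-4-yn-3-ol (racemic)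
Conditions: n-BuLi, THF, −78 °C; then 2, −78 → 0 °C; aq NH4Cl
Reagents that add atoms: none
Why: Addition of the lithium acetylide of 1 to aldehyde 2 (alkynylation of a carbonyl group) forms the C11–C6 bond; the carbinol carbon (future C6) is racemic, which is harmless because C6 ends as an sp2 carbon.

Step 2
Reactants: 3 8-[(tert-butyldimethylsilyl)oxy]-1-[(tert-butyldiphenylsilyl)oxy]oct-4-yn-3-ol
Product: 4 8-[(tert-butyldimethylsilyl)oxy]-1-[(tert-butyldiphenylsilyl)oxy]-3-[(4-methoxybenzyl)oxy]oct-4-yne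
Conditions: NaH, 4-methoxybenzyl chloride, Bu4NI (cat.), THF/DMF, 0 °C → rt
Reagents that add atoms: 4-methoxybenzyl chloride, COc1ccc(CCl)cc1
Why: Williamson ether synthesis masks the propargylic hydroxyl as a 4-methoxybenzyl ether that is orthogonal to both silyl ethers, to the later carbamate and to all carbanion chemistry.

Step 3
Reactants: 4 8-[(tert-butyldimethylsilyl)oxy]-1-[(tert-butyldiphenylsilyl)oxy]-3-[(4-methoxybenzyl)oxy]oct-4-yne
Product: 5 8-[(tert-butyldiphenylsilyl)oxy]-6-[(4-methoxybenzyl)oxy]oct-4-yn-1-ol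
Conditions: pyridinium p-toluenesulfonate, EtOH, 50 °C
Reagents that add atoms: none
Why: Acid-catalysed solvolysis removes the primary tert-butyldimethylsilyl ether much faster than the bulkier tert-butyldiphenylsilyl ether, and the benzyl-type ether is inert.

Step 4
Reactants: 5 8-[(tert-butyldiphenylsilyl)oxy]-6-[(4-methoxybenzyl)oxy]oct-4-yn-1-ol
Product: 6 8-[(tert-butyldiphenylsilyl)oxy]-6-[(4-methoxybenzyl)oxy]oct-4-ynal
Conditions: Dess–Martin periodinane, CH2Cl2, 0 °C → rt
Reagents that add atoms: none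
Why: Hypervalent-iodine (Dess–Martin) oxidation takes the primary alcohol to the aldehyde under neutral conditions without touching the alkyne or the ethers.

Step 5
Reactants: 6 8-[(tert-butyldiphenylsilyl)oxy]-6-[(4-methoxybenzyl)oxy]oct-4-ynal
Product: 7 (2E)-10-[(tert-butyldiphenylsilyl)oxy]-8-[(4-methoxybenzyl)oxy]dec-2-en-6-ynal
Conditions: Ph3P=CHCHO, toluene, 80 °C
Reagents that add atoms: (triphenylphosphoranylidene)acetaldehyde, O=CC=P(c1ccccc1)(c1ccccc1)c1ccccc1
Why: Wittig olefination with the stabilised formylmethylene ylide gives the (E)-enal and adds C22 and C16.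

Step 6
Reactants: 7 (2E)-10-[(tert-butyldiphenylsilyl)oxy]-8-[(4-methoxybenzyl)oxy]dec-2-en-6-ynal
Product: 8 (3S)-10-[(tert-butyldiphenylsilyl)oxy]-8-[(4-methoxybenzyl)oxy]-3-(nitromethyl)dec-6-ynal (C8 epimers)
Conditions: CH3NO2, (R)-α,α-diphenylprolinol trimethylsilyl ether (10 mol %), PhCO2H (20 mol %), MeOH, rt
Reagents that add atoms: nitromethane, C[N+](=O)[O-]
Why: Iminium-catalysed asymmetric Michael addition: the (R)-configured diarylprolinol silyl ether shields one face of the (E)-iminium ion, so nitromethane adds to C19 from the open face and sets C19 (3S in 8), bringing in C18 and N17.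

Step 7
Reactants: 8 (3S)-10-[(tert-butyldiphenylsilyl)oxy]-8-[(4-methoxybenzyl)oxy]-3-(nitromethyl)dec-6-ynal
Product: 9 (3S)-10-[(tert-butyldiphenylsilyl)oxy]-8-[(4-methoxybenzyl)oxy]-3-(nitromethyl)dec-6-ynoic acid
Conditions: NaClO2, NaH2PO4, 2-methylbut-2-ene, t-BuOH/H2O, 0 °C → rt
Reagents that add atoms: sodium chlorite, [Na+].[O-]Cl=O
Why: Pinnick oxidation converts the aldehyde into the acid (C16) without epimerising C19 or affecting the nitro group.

Step 8
Reactants: 9 (3S)-10-[(tert-butyldiphenylsilyl)oxy]-8-[(4-methoxybenzyl)oxy]-3-(nitromethyl)dec-6-ynoic acid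
Product: 11 (4S)-4-R-pyrrolidin-2-one, via amino acid 10 (not isolated)
Conditions: Zn, AcOH, rt; filter; then Et3N, toluene, 110 °C
Reagents that add atoms: none
Why: Zinc reduces the nitro group to the amine, and the γ-amino acid lactamises on heating (5-exo-trig acyl substitution), so N17–C18–C19–C22–C16 becomes a five-membered template with C19 unchanged.

Step 9
Reactants: 11 (4S)-4-R-pyrrolidin-2-one
Product: 12 tert-butyl (4S)-2-oxo-4-R-pyrrolidine-1-carboxylate
Conditions: Boc2O, DMAP (cat.), Et3N, CH2Cl2, rt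
Reagents that add atoms: di-tert-butyl dicarbonate, CC(C)(C)OC(=O)OC(=O)OC(C)(C)C
Why: N-Acylation with Boc2O activates the lactam carbonyl for the later ring opening and acidifies the C22 hydrogens.

Step 10
Reactants: 12 tert-butyl (4S)-2-oxo-4-R-pyrrolidine-1-carboxylate
Product: 13 tert-butyl (4S)-3-acetyl-2-oxo-4-R-pyrrolidine-1-carboxylate (C3 epimers)
Conditions: LiN(SiMe3)2, THF, −78 °C; then CH3C(O)N(OMe)Me, −78 → −40 °C; aq NH4Cl
Reagents that add atoms: N-methoxy-N-methylacetamide, CC(=O)N(C)OC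
Why: Claisen-type C-acylation of the lactam lithium enolate with an N-methoxy-N-methyl amide, whose stable tetrahedral adduct prevents proton transfer and double reaction, installs the acetyl group (future C12–C13) on C22; the C22 configuration is not yet fixed.

Step 11
Reactants: 13 tert-butyl (4S)-3-acetyl-2-oxo-4-R-pyrrolidine-1-carboxylate
Product: 14 tert-butyl (3S,4S)-3-acetyl-3-methyl-2-oxo-4-R-pyrrolidine-1-carboxylate
Conditions: K2CO3, CH3I, acetone, rt
Reagents that add atoms: iodomethane, CI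
Why: C-Alkylation of the β-keto lactam enolate: iodomethane approaches the planar enolate anti to the C19 side chain, so C23 ends trans to that chain (cis to H–C19) and the quaternary centre C22 is set by substrate control.

Step 12
Reactants: 14 tert-butyl (3S,4S)-3-acetyl-3-methyl-2-oxo-4-R-pyrrolidine-1-carboxylate
Product: 16 tert-butyl (3S,4S)-3-ethynyl-3-methyl-2-oxo-4-R-pyrrolidine-1-carboxylate, via enol phosphate 15 (not isolated)
Conditions: LiN(iPr)2, THF, −78 °C; ClP(O)(OEt)2; then LiN(iPr)2 (2.3 equiv), −78 → 0 °C; aq NH4Cl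
Reagents that add atoms: none
Why: Enol phosphate formation at the only enolisable position and base-induced β-elimination convert the methyl ketone into the terminal alkyne C12≡C13, and the quaternary C22 cannot epimerise.

Step 13
Reactants: 16 tert-butyl (3S,4S)-3-ethynyl-3-methyl-2-oxo-4-R-pyrrolidine-1-carboxylate
Product: 17 tert-butyl N-[(2S,3S)-3-acetyl-3-methyl-2-R-pent-4-yn-1-yl]carbamate
Conditions: MeMgBr (3.5 equiv), THF, −78 → −20 °C; aq NH4Cl
Reagents that add atoms: methylmagnesium bromide, C[Mg]Br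
Why: Grignard addition to the Boc-activated (imide-like) lactam carbonyl gives a tetrahedral adduct that collapses on work-up to the C16 methyl ketone (C15 added) and the Boc-protected C18 amine; extra reagent is consumed by the alkyne C–H, and C22 and C19 are untouched.

Step 14
Reactants: 18 2-oxobutanoic acid
Product: 19 2-oxobutanoyl chloride
Conditions: Cl2CHOCH3, neat, 50 °C; used crude
Reagents that add atoms: dichloro(methoxy)methane, COC(Cl)Cl
Why: Dichloromethyl methyl ether converts the α-keto acid into its acid chloride (acyl chloride formation) without the decarbonylation that harsher chlorinating agents cause.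

Step 15
Reactants: 17 tert-butyl N-[(2S,3S)-3-acetyl-3-methyl-2-R-pent-4-yn-1-yl]carbamate; 19 2-oxobutanoyl chloride
Product: 20 tert-butyl N-[(2S,3S)-3-acetyl-3-methyl-6,7-dioxo-2-R-non-4-yn-1-yl]carbamate
Conditions: CuI (5 mol %), Et3N, THF, 0 °C → rt
Reagents that add atoms: none
Why: Copper-catalysed coupling of a terminal alkyne with an acid chloride (via the copper acetylide) attaches C14 and C27 to C13; the acyl carbon has no α-hydrogen, so no ketene is formed, and the carbamate N–H is not acylated under these conditions.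

Step 16
Reactants: 20 tert-butyl N-[(2S,3S)-3-acetyl-3-methyl-6,7-dioxo-2-R-non-4-yn-1-yl]carbamate
Product: 21 tert-butyl N-[(2S,3S)-3-acetyl-2-{7-[(tert-butyldiphenylsilyl)oxy]-5-hydroxyhept-3-yn-1-yl}-3-methyl-6,7-dioxonon-4-yn-1-yl]carbamate
Conditions: DDQ, CH2Cl2/pH 7 buffer, 0 °C
Reagents that add atoms: none
Why: Oxidative cleavage of the 4-methoxybenzyl ether by DDQ (hydride abstraction then hydrolysis) frees the propargylic hydroxyl while silyl ether, carbamate and ynedione stay intact.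

Step 17
Reactants: 21 tert-butyl N-[(2S,3S)-3-acetyl-2-{7-[(tert-butyldiphenylsilyl)oxy]-5-hydroxyhept-3-yn-1-yl}-3-methyl-6,7-dioxonon-4-yn-1-yl]carbamate
Product: 23 tert-butyl N-[(2S,3S)-3-acetyl-2-{7-[(tert-butyldiphenylsilyl)oxy]-3-(phenylsulfonyl)hepta-3,4-dien-1-yl}-3-methyl-6,7-dioxonon-4-yn-1-yl]carbamate (allene epimers), via propargylic sulfinate 22 (not isolated)
Conditions: PhS(O)Cl, i-Pr2NEt, CH2Cl2, −78 °C; then AgSbF6 (5 mol %), CH2Cl2, rt
Reagents that add atoms: benzenesulfinyl chloride, O=S(Cl)c1ccccc1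
Why: O-Sulfinylation followed by silver-catalysed [2,3]-sigmatropic rearrangement of the propargylic sulfinate gives the allenyl sulfone with sulfur on C10 and avoids any oxidant that would attack the 1,2-dione; the allene axis forms as a mixture.

Step 18
Reactants: 23 tert-butyl N-[(2S,3S)-3-acetyl-2-{7-[(tert-butyldiphenylsilyl)oxy]-3-(phenylsulfonyl)hepta-3,4-dien-1-yl}-3-methyl-6,7-dioxonon-4-yn-1-yl]carbamate
Product: 24 rings A/C dienone: cyclopentenone ring A (C5=O, C13=C12) fused to cycloheptene ring C (C10=C11), with PhSO2 on C10, CH2CH2OSi(t-Bu)Ph2 on C6, 2-oxobutanoyl on C13, acetyl and methyl on C22 and CH2NHBoc on C19 (C19 S, C22 S; C6 epimers)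
Conditions: [RhCl(CO)2]2 (5 mol %), CO (1 atm), toluene, 80 °C
Reagents that add atoms: carbon monoxide, [C-]#[O+]
Why: Rhodium-catalysed allenic Pauson–Khand reaction: the sulfonyl group on the proximal allene carbon steers oxidative cyclisation to the distal C11=C6 π-bond, so CO insertion forms C11–C12, C6–C5 and C5–C13 and closes rings A and C together, leaving the C10=C11 vinyl sulfone; C6 arises as a mixture and C19 and C22 are spectators.

Step 19
Reactants: 24 rings A/C dienone with CH2NHBoc on C19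
Product: 27 rings A/C/D/E β-hydroxy ketimine: ring E closed as the C16=N17 imine and ring D closed by the C15–C14 bond with C14 carrying OH and propanoyl, via primary amine 25 (not isolated), via cyclic imine 26 (not isolated)
Conditions: CF3CO2H, CH2Cl2, 0 °C; evaporate; then NaOAc, AcOH, MeCN, 40 °C
Reagents that add atoms: none
Why: Acidolysis of the Boc group frees the C18 amine, which condenses with the C16 ketone to the five-membered ketimine (ring E), and its enamine tautomer then adds to the activated C14 ketone in an intramolecular enamine (aza-ene type) aldol reaction closing six-membered ring D; the addition is reversible, and the C14 epimer drawn is the one that step 20 removes from the equilibrium.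

Step 20
Reactants: 27 rings A/C/D/E β-hydroxy ketimine
Product: 28 rings A/C/D/E/F carbinolamine: N17–C24–C25(C26)–C27(=O)–C14 bridge closed, OH on C16, PhSO2 still on C10 and the silyloxyethyl chain on C6
Conditions: aq CH2O (37 %, 1.5 equiv), AcOH, MeCN, 50 °C
Reagents that add atoms: formaldehyde, C=O; water, O
Why: Three-component Mannich reaction made intramolecular: N17 (as the hydrated carbinolamine of the ketimine) and formaldehyde give an N-methyleneiminium ion that is captured by the C25 enol of the ethyl ketone, closing seven-membered ring F with C16 held as the bridgehead carbinolamine because the bicyclic frame allows neither an iminium ion nor an enamine there; C16 and C14 follow from the bridged ring system, and C25, being α to the C27 ketone, should equilibrate to the epimer with C26 on the convex face.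

Step 21
Reactants: 28 rings A/C/D/E/F carbinolamine with PhSO2 on C10
Product: 29 deacetyl target in its C5-keto form (rings A–F complete; C6 epimers)
Conditions: Bu4NF (2.5 equiv), THF, 0 °C → rt; then AcOH
Reagents that add atoms: none
Why: Fluoride cleaves the Si–O9 bond, and the alkoxide adds to C10, the sulfonyl-bearing δ-carbon of the C5=O/C13=C12/C11=C10 dienone, to give a delocalised dienolate that expels benzenesulfinate and restores the C10=C11 bond, now as the enol ether of ring B. The closest known reaction type is nucleophilic vinylic substitution (addition–elimination) of alkoxides on β-sulfonyl enones, here in its vinylogous form. Ring B closes in the 6-endo-trig mode (O9 onto C10 with the C10=C11 bond inside the new ring). No stereocentre is created; C6 stays epimerisable and becomes sp2 in step 22. The step needs attack at C10 rather than sulfone-directed Michael addition at C11 (5-exo, would build a quaternary centre) or hemiketal formation at C5, and this is secured because only the C10 adduct can lose sulfinate irreversibly while the other adducts revert; the tertiary hydroxyls on C14 and C16 cannot reach C10.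

Step 22
Reactants: 29 deacetyl target in its C5-keto form
Product: 30 CNP0309418.1 (target)
Conditions: Ac2O, Et3N, DMAP (5 mol %), CH2Cl2, −20 °C
Reagents that add atoms: acetic anhydride, CC(=O)OC(C)=O
Why: O-Acylation of an enolate (enol acetate formation): deprotonation at C6 gives the 2-oxidofulvene (cyclopentadienide-like) anion, which is acetylated on the C5 oxygen to give the C5=C6, C11=C10, C12=C13 fulvene, while the hindered tertiary hydroxyls on C14 and C16 are not acylated at low temperature; the stray C6 stereocentre disappears.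

Compound list
1 | tert-butyldimethyl(pent-4-yn-1-yloxy)silane | C#CCCCO[Si](C)(C)C(C)(C)C | starting material
2 | 3-[(tert-butyldiphenylsilyl)oxy]propanal | O=CCCO[Si](C(C)(C)C)(c1ccccc1)c1ccccc1 | starting material
3 | 8-[(tert-butyldimethylsilyl)oxy]-1-[(tert-butyldiphenylsilyl)oxy]oct-4-yn-3-ol (racemic) | CC(C)(C)[Si](C)(C)OCCCC#CC(O)CCO[Si](C(C)(C)C)(c1ccccc1)c1ccccc1 | intermediate
4 | 8-[(tert-butyldimethylsilyl)oxy]-1-[(tert-butyldiphenylsilyl)oxy]-3-[(4-methoxybenzyl)oxy]oct-4-yne | CC(C)(C)[Si](C)(C)OCCCC#CC(OCc1ccc(OC)cc1)CCO[Si](C(C)(C)C)(c1ccccc1)c1ccccc1 | intermediate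
5 | 8-[(tert-butyldiphenylsilyl)oxy]-6-[(4-methoxybenzyl)oxy]oct-4-yn-1-ol | OCCCC#CC(OCc1ccc(OC)cc1)CCO[Si](C(C)(C)C)(c1ccccc1)c1ccccc1 | intermediate
6 | 8-[(tert-butyldiphenylsilyl)oxy]-6-[(4-methoxybenzyl)oxy]oct-4-ynal | O=CCCC#CC(OCc1ccc(OC)cc1)CCO[Si](C(C)(C)C)(c1ccccc1)c1ccccc1 | intermediate
7 | (2E)-10-[(tert-butyldiphenylsilyl)oxy]-8-[(4-methoxybenzyl)oxy]dec-2-en-6-ynal | O=C/C=C/CCC#CC(OCc1ccc(OC)cc1)CCO[Si](C(C)(C)C)(c1ccccc1)c1ccccc1 | intermediate
8 | (3S)-10-[(tert-butyldiphenylsilyl)oxy]-8-[(4-methoxybenzyl)oxy]-3-(nitromethyl)dec-6-ynal | O=CC[C@@H](C[N+](=O)[O-])CCC#CC(OCc1ccc(OC)cc1)CCO[Si](C(C)(C)C)(c1ccccc1)c1ccccc1 | intermediate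
9 | (3S)-10-[(tert-butyldiphenylsilyl)oxy]-8-[(4-methoxybenzyl)oxy]-3-(nitromethyl)dec-6-ynoic acid | OC(=O)C[C@@H](C[N+](=O)[O-])CCC#CC(OCc1ccc(OC)cc1)CCO[Si](C(C)(C)C)(c1ccccc1)c1ccccc1 | intermediate
10 | (3S)-3-(aminomethyl)-10-[(tert-butyldiphenylsilyl)oxy]-8-[(4-methoxybenzyl)oxy]dec-6-ynoic acid | OC(=O)C[C@@H](CN)CCC#CC(OCc1ccc(OC)cc1)CCO[Si](C(C)(C)C)(c1ccccc1)c1ccccc1 | intermediate
11 | (4S)-4-R-pyrrolidin-2-one | O=C1C[C@H](CCC#CC(OCc2ccc(OC)cc2)CCO[Si](C(C)(C)C)(c2ccccc2)c2ccccc2)CN1 | intermediate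
12 | tert-butyl (4S)-2-oxo-4-R-pyrrolidine-1-carboxylate | O=C1C[C@H](CCC#CC(OCc2ccc(OC)cc2)CCO[Si](C(C)(C)C)(c2ccccc2)c2ccccc2)CN1C(=O)OC(C)(C)C | intermediate
13 | tert-butyl (4S)-3-acetyl-2-oxo-4-R-pyrrolidine-1-carboxylate (C3 epimers) | CC(=O)C1[C@H](CCC#CC(OCc2ccc(OC)cc2)CCO[Si](C(C)(C)C)(c2ccccc2)c2ccccc2)CN(C(=O)OC(C)(C)C)C1=O | intermediate
14 | tert-butyl (3S,4S)-3-acetyl-3-methyl-2-oxo-4-R-pyrrolidine-1-carboxylate | CC(=O)[C@]1(C)[C@H](CCC#CC(OCc2ccc(OC)cc2)CCO[Si](C(C)(C)C)(c2ccccc2)c2ccccc2)CN(C(=O)OC(C)(C)C)C1=O | intermediate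
15 | tert-butyl (3S,4S)-3-{1-[(diethoxyphosphoryl)oxy]ethenyl}-3-methyl-2-oxo-4-R-pyrrolidine-1-carboxylate | C=C(OP(=O)(OCC)OCC)[C@]1(C)[C@H](CCC#CC(OCc2ccc(OC)cc2)CCO[Si](C(C)(C)C)(c2ccccc2)c2ccccc2)CN(C(=O)OC(C)(C)C)C1=O | intermediate
16 | tert-butyl (3S,4S)-3-ethynyl-3-methyl-2-oxo-4-R-pyrrolidine-1-carboxylate | C#C[C@]1(C)[C@H](CCC#CC(OCc2ccc(OC)cc2)CCO[Si](C(C)(C)C)(c2ccccc2)c2ccccc2)CN(C(=O)OC(C)(C)C)C1=O | intermediate
17 | tert-butyl N-[(2S,3S)-3-acetyl-3-methyl-2-R-pent-4-yn-1-yl]carbamate | CC(=O)[C@](C)(C#C)[C@H](CCC#CC(OCc1ccc(OC)cc1)CCO[Si](C(C)(C)C)(c1ccccc1)c1ccccc1)CNC(=O)OC(C)(C)C | intermediate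
18 | 2-oxobutanoic acid | CCC(=O)C(=O)O | starting material
19 | 2-oxobutanoyl chloride | CCC(=O)C(=O)Cl | intermediate
20 | tert-butyl N-[(2S,3S)-3-acetyl-3-methyl-6,7-dioxo-2-R-non-4-yn-1-yl]carbamate | CC(=O)[C@](C)(C#CC(=O)C(=O)CC)[C@H](CCC#CC(OCc1ccc(OC)cc1)CCO[Si](C(C)(C)C)(c1ccccc1)c1ccccc1)CNC(=O)OC(C)(C)C | intermediate
21 | tert-butyl N-[(2S,3S)-3-acetyl-2-{7-[(tert-butyldiphenylsilyl)oxy]-5-hydroxyhept-3-yn-1-yl}-3-methyl-6,7-dioxonon-4-yn-1-yl]carbamate | CC(=O)[C@](C)(C#CC(=O)C(=O)CC)[C@H](CCC#CC(O)CCO[Si](C(C)(C)C)(c1ccccc1)c1ccccc1)CNC(=O)OC(C)(C)C | intermediate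
22 | benzenesulfinate ester of 21 at the propargylic hydroxyl | CC(=O)[C@](C)(C#CC(=O)C(=O)CC)[C@H](CCC#CC(OS(=O)c1ccccc1)CCO[Si](C(C)(C)C)(c1ccccc1)c1ccccc1)CNC(=O)OC(C)(C)C | intermediate
23 | tert-butyl N-[(2S,3S)-3-acetyl-2-{7-[(tert-butyldiphenylsilyl)oxy]-3-(phenylsulfonyl)hepta-3,4-dien-1-yl}-3-methyl-6,7-dioxonon-4-yn-1-yl]carbamate | CC(=O)[C@](C)(C#CC(=O)C(=O)CC)[C@H](CCC(=C=CCCO[Si](C(C)(C)C)(c1ccccc1)c1ccccc1)S(=O)(=O)c1ccccc1)CNC(=O)OC(C)(C)C | intermediate
24 | rings A/C dienone: PhSO2 on C10, CH2CH2OSi(t-Bu)Ph2 on C6, 2-oxobutanoyl on C13, acetyl and methyl on C22, CH2NHBoc on C19 | CCC(=O)C(=O)C1=C2[C@@](C)(C(C)=O)[C@@H](CNC(=O)OC(C)(C)C)CCC(S(=O)(=O)c3ccccc3)=C2C(CCO[Si](C(C)(C)C)(c3ccccc3)c3ccccc3)C1=O | intermediate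
25 | primary amine from 24 (Boc removed) | CCC(=O)C(=O)C1=C2[C@@](C)(C(C)=O)[C@@H](CN)CCC(S(=O)(=O)c3ccccc3)=C2C(CCO[Si](C(C)(C)C)(c3ccccc3)c3ccccc3)C1=O | intermediate
26 | cyclic ketimine (ring E closed, C16=N17, C15 methyl) | CCC(=O)C(=O)C1=C2[C@@]3(C)C(C)=NC[C@H]3CCC(S(=O)(=O)c4ccccc4)=C2C(CCO[Si](C(C)(C)C)(c4ccccc4)c4ccccc4)C1=O | intermediate
27 | rings A/C/D/E β-hydroxy ketimine (C14 carries OH and propanoyl) | O=C1C(CCO[Si](C(C)(C)C)(c5ccccc5)c5ccccc5)C(=C3S(=O)(=O)c5ccccc5)C2=C1[C@@](O)(C(=O)CC)CC4=NC[C@@H](CC3)[C@@]24C | intermediate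
28 | rings A/C/D/E/F carbinolamine with PhSO2 on C10 and the silyloxyethyl chain on C6 | O=C1C(CCO[Si](C(C)(C)C)(c5ccccc5)c5ccccc5)C(=C3S(=O)(=O)c5ccccc5)C2=C1[C@]1(O)C[C@@]4(O)N(C[C@@H](CC3)[C@@]24C)C[C@@H](C)C1=O | intermediate
29 | deacetyl target, C5-keto tautomer (rings A–F; C6 epimers) | O=C1C2CCOC3=C2C2=C1[C@]1(O)C[C@@]4(O)N(C[C@@H](CC3)[C@@]24C)C[C@@H](C)C1=O | intermediate
30 | CNP0309418.1 | CC(=O)OC1=C2CCOC3=C2C2=C1[C@]1(O)C[C@@]4(O)N(C[C@@H](CC3)[C@@]24C)C[C@@H](C)C1=O | target

Total step count: 22. Longest linear sequence: 21 steps (steps 1–13 and 15–22; step 14 prepares the acylating agent).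

Steps most likely to fail

Step 18. The chelating, strongly electron-poor 1,2-dione may sequester the rhodium catalyst, or the allenyl sulfone may isomerise before cyclocarbonylation sets in. The fallback masks the dione; it sets out from 20 and comes back at 27. Treatment of 20 with HC(OMe)3, MeOH and pyridinium p-toluenesulfonate should give the mono(dimethyl ketal) F1 (ketal at C27; the C14 regioisomer would serve equally). DDQ then gives the propargylic alcohol F2. PhS(O)Cl/i-Pr2NEt gives the propargylic sulfinate F3, which AgSbF6 rearranges to the allenyl sulfone F4. The same [RhCl(CO)2]2/CO conditions on this ordinary ynone should give the ketal-protected dienone F5. CF3CO2H/H2O then removes the ketal together with the Boc group, and the buffer stage of step 19 delivers 27.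

Step 19. The liberated primary amine may add to the tetrasubstituted C12 acceptor or condense with the dione instead of C16, and the aldol adduct may dehydrate. The fallback never frees the nitrogen before ring D is closed; it sets out from 24 and comes back at 27. Pyridinium p-toluenesulfonate in toluene at 80 °C should cyclise and dehydrate the keto carbamate to the N-Boc 2-methylidenepyrrolidine (enecarbamate) F6. Cu(OTf)2 (10 mol %) in CH2Cl2 at 0 °C then promotes intramolecular enecarbamate addition to the C14 ketone, giving the ring-D product as the N-Boc endocyclic enecarbamate F7. CF3CO2H in CH2Cl2 followed by NaHCO3 removes the Boc group and gives the imine 27.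

Step 20. The N-methyleneiminium ion may form without being captured by the C25 enol, so that N-hydroxymethyl and aminal species accumulate instead of the seven-membered ring. The fallback reverses the polarity of the ring closure; it sets out from 27 and comes back at 28. α-Methylenation of the ethyl ketone with (CH2O)n and i-Pr2NH2+ CF3CO2− in THF at reflux should give the isopropenyl ketone F8. N17 then closes ring F by intramolecular aza-Michael addition to C24 with hydration at C16 (NaOAc/AcOH buffer, aq MeCN, 40 °C), giving 28.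

Further compounds
F1 | step 18 | mono(dimethyl ketal) of 20 at C27: tert-butyl N-[(2S,3S)-3-acetyl-7,7-dimethoxy-3-methyl-6-oxo-2-R-non-4-yn-1-yl]carbamate | CC(=O)[C@](C)(C#CC(=O)C(OC)(OC)CC)[C@H](CCC#CC(OCc1ccc(OC)cc1)CCO[Si](C(C)(C)C)(c1ccccc1)c1ccccc1)CNC(=O)OC(C)(C)C
F2 | step 18 | propargylic alcohol from F1 (4-methoxybenzyl group removed) | CC(=O)[C@](C)(C#CC(=O)C(OC)(OC)CC)[C@H](CCC#CC(O)CCO[Si](C(C)(C)C)(c1ccccc1)c1ccccc1)CNC(=O)OC(C)(C)C
F3 | step 18 | benzenesulfinate ester of F2 | CC(=O)[C@](C)(C#CC(=O)C(OC)(OC)CC)[C@H](CCC#CC(OS(=O)c1ccccc1)CCO[Si](C(C)(C)C)(c1ccccc1)c1ccccc1)CNC(=O)OC(C)(C)C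
F4 | step 18 | allenyl sulfone, C27 dimethyl ketal analogue of 23 | CC(=O)[C@](C)(C#CC(=O)C(OC)(OC)CC)[C@H](CCC(=C=CCCO[Si](C(C)(C)C)(c1ccccc1)c1ccccc1)S(=O)(=O)c1ccccc1)CNC(=O)OC(C)(C)C
F5 | step 18 | rings A/C dienone, C27 dimethyl ketal analogue of 24 | CCC(OC)(OC)C(=O)C1=C2[C@@](C)(C(C)=O)[C@@H](CNC(=O)OC(C)(C)C)CCC(S(=O)(=O)c3ccccc3)=C2C(CCO[Si](C(C)(C)C)(c3ccccc3)c3ccccc3)C1=O
F6 | step 19 | N-Boc 2-methylidenepyrrolidine (enecarbamate) from 24, ring E closed with C16=C15H2 | CCC(=O)C(=O)C1=C2[C@@]3(C)C(=C)N(C(=O)OC(C)(C)C)C[C@H]3CCC(S(=O)(=O)c4ccccc4)=C2C(CCO[Si](C(C)(C)C)(c4ccccc4)c4ccccc4)C1=O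
F7 | step 19 | ring-D aldol product as N-Boc endocyclic enecarbamate (C16=C15), C14 carrying OH and propanoyl | O=C1C(CCO[Si](C(C)(C)C)(c5ccccc5)c5ccccc5)C(=C3S(=O)(=O)c5ccccc5)C2=C1[C@@](O)(C(=O)CC)C=C4N(C(=O)OC(C)(C)C)C[C@@H](CC3)[C@@]24C
F8 | step 20 | isopropenyl ketone analogue of 27 (C27(=O)–C25(=C24H2)–C26H3) | O=C1C(CCO[Si](C(C)(C)C)(c5ccccc5)c5ccccc5)C(=C3S(=O)(=O)c5ccccc5)C2=C1[C@@](O)(C(=O)C(C)=C)CC4=NC[C@@H](CC3)[C@@]24C
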